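The C2–C3 bond of the pyranone ring C is the disconnection on which everything rests. C2 is a benzylic carbon bound to the ring oxygen O1, so O1–C2–aryl is recognised as a 4-silyloxybenzyl ether of the ring A phenol, while C3–C4 is a diazoacetyl group on C4a. A chiral dirhodium carboxylate should turn this open diazoketone into the (2S)-flavanone in one operation: the carbene at C3 inserts into one of the two enantiotopic benzylic C–H bonds, closing ring C and setting C2. The 8-prenyl group is placed earlier by a para-Claisen–Cope rearrangement; the 3-hydroxyl follows by Rubottom oxidation anti to the 2-aryl group.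

Key step: step 6

Remark: the sense of induction of the chiral dirhodium catalyst on this substrate cannot be predicted with certainty; the route is written for the ligand enantiomer that delivers 2S, and the first run shows which one that is.

Abbreviations: TBS = tert-butyldimethylsilyl, TMS = trimethylsilyl, prenyl = 3-methylbut-2-enyl. Flavonoid numbering (O1, C2, C3, C4, C4a, C5 to C8, C8a) is used for the chromanones and acetophenone locants for the open-chain precursors.

Step 1
Reactants: 1 1-(2,6-dihydroxy-4-methoxyphenyl)ethanone; 2 [4-(TBS-oxy)phenyl]methanol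
Product: 3 1-[2-{[4-(TBS-oxy)phenyl]methoxy}-6-hydroxy-4-methoxyphenyl]ethanone
Conditions: PPh3, DIAD, THF, 0 °C to rt (1.0 equiv of 2)
Reagents that add atoms: none
Why: Mitsunobu etherification of a symmetric diphenol, which should stop at the monoether because the remaining hydroxyl is locked in a hydrogen bond to the acetyl group; no stereocenter is formed.

Step 2
Reactants: 3 1-[2-{[4-(TBS-oxy)phenyl]methoxy}-6-hydroxy-4-methoxyphenyl]ethanone; 4 3-methylbut-2-en-1-ol
Product: 5 1-[2-{[4-(TBS-oxy)phenyl]methoxy}-4-methoxy-6-(prenyloxy)phenyl]ethanone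
Conditions: PPh3, DIAD, THF, 0 °C to rt
Reagents that add atoms: none
Why: Mitsunobu etherification of the chelated phenol under neutral conditions, which spares the aryl silyl ether and the ketone and places the prenyl group on the oxygen that later becomes the 5-hydroxyl.

Step 3
Reactants: 5 1-[2-{[4-(TBS-oxy)phenyl]methoxy}-4-methoxy-6-(prenyloxy)phenyl]ethanone
Product: 8 1-[2-{[4-(TBS-oxy)phenyl]methoxy}-6-hydroxy-4-methoxy-3-prenylphenyl]ethanone, via ortho-dienone 6 (not isolated), via para-dienone 7 (not isolated)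
Conditions: Eu(fod)3 (europium tris(6,6,7,7,8,8,8-heptafluoro-2,2-dimethyloctane-3,5-dionate), 10 mol %), NaHCO3, PhCl, 85 °C
Reagents that add atoms: none
Why: Lewis-acid-catalysed aromatic Claisen rearrangement to the ortho-dienone followed by a Cope shift (para-Claisen–Cope), so that the allyl unit is inverted twice and a linear prenyl group should arrive para to the oxygen it left, on the carbon between the benzyloxy and methoxy groups, before tautomerization restores the phenol.

Step 4
Reactants: 8 1-[2-{[4-(TBS-oxy)phenyl]methoxy}-6-hydroxy-4-methoxy-3-prenylphenyl]ethanone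
Product: 9 1-[6-(TBS-oxy)-2-{[4-(TBS-oxy)phenyl]methoxy}-4-methoxy-3-prenylphenyl]ethanone
Conditions: TBSCl, imidazole, DMAP (cat.), DMF, 40 °C
Reagents that add atoms: tert-butyldimethylsilyl chloride, CC(C)(C)[Si](C)(C)Cl
Why: Silylation of the chelated phenol, which removes the O–H bond that would otherwise trap the carbene and leaves a bulky ortho oxygen that carries no α-C–H bond.

Step 5
Reactants: 9 1-[6-(TBS-oxy)-2-{[4-(TBS-oxy)phenyl]methoxy}-4-methoxy-3-prenylphenyl]ethanone
Product: 11 2-diazo-1-[6-(TBS-oxy)-2-{[4-(TBS-oxy)phenyl]methoxy}-4-methoxy-3-prenylphenyl]ethanone, via trifluoroacetyl ketone 10 (not isolated)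
Conditions: LiN(SiMe3)2, THF, −78 °C; CF3CO2CH2CF3; 5% aq. HCl quench; then MsN3, Et3N, H2O, MeCN, rt
Reagents that add atoms: methanesulfonyl azide, CS(=O)(=O)N=[N+]=[N-] (the trifluoroacetyl group of 10 comes from 2,2,2-trifluoroethyl trifluoroacetate, O=C(OCC(F)(F)F)C(F)(F)F, and is lost again)
Why: Detrifluoroacetylative diazo transfer (Regitz type), in which the kinetic lithium enolate of the methyl ketone is trifluoroacetylated at low temperature and the activated 1,3-diketone then accepts the diazo group from the sulfonyl azide with loss of the trifluoroacetyl group as the N-sulfonyl amide.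

Step 6
Reactants: 11 2-diazo-1-[6-(TBS-oxy)-2-{[4-(TBS-oxy)phenyl]methoxy}-4-methoxy-3-prenylphenyl]ethanone
Product: 12 (2S)-5-(TBS-oxy)-2-[4-(TBS-oxy)phenyl]-7-methoxy-8-prenylchroman-4-one
Conditions: Rh2(BSP)4 (dirhodium tetrakis[N-(benzenesulfonyl)prolinate], 1 mol %, ligand enantiomer chosen for 2S), CH2Cl2, slow addition of 11 at high dilution, 0 °C to rt
Reagents that add atoms: none
Why: Dirhodium-catalysed loss of N2 gives an electrophilic rhodium carbene at C3 that inserts, in a concerted and asynchronous hydride-transfer-like three-centre step, into a benzylic C–H bond of the O1–CH2–aryl group and so forms C2–C3 with retention at carbon. The closest known reaction type is the dirhodium-carboxylate-catalysed intramolecular C–H insertion of 2-alkoxyaryl diazoketones next to the ether oxygen, which gives 2-substituted chroman-4-ones and has been run with chiral prolinate ligands. Ring C closes as a 1,6-insertion through a six-membered cyclic transition state made of C3, C4, C4a, C8a, O1 and C2. The one new stereocenter, C2, is set by the chiral carboxylate ligands, which distinguish the two enantiotopic benzylic hydrogens (catalyst control, 2S required). The step needs insertion to win over oxonium ylide formation at O1 with [1,2]-shift of the benzyl group, over reaction at the 5-oxygen and over cyclopropanation of the prenyl alkene. The C–H bond is activated twice (ether oxygen and electron-rich 4-silyloxyphenyl ring), the 5-oxygen is a bulky silyl ether of low donor ability, the prenyl group sits meta to the carbene-bearing chain and cannot reach it, and slow addition suppresses bimolecular pathways.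

Step 7
Reactants: 12 (2S)-5-(TBS-oxy)-2-[4-(TBS-oxy)phenyl]-7-methoxy-8-prenylchroman-4-one
Product: 15 (2R,3R)-5-(TBS-oxy)-2-[4-(TBS-oxy)phenyl]-3-hydroxy-7-methoxy-8-prenylchroman-4-one, via silyl enol ether 13 (not isolated), via siloxy epoxide 14 (not isolated)
Conditions: TMSOTf, Et3N, CH2Cl2, 0 °C; volatiles off, pentane filtration; DMDO (1.0 equiv), acetone–CH2Cl2, −78 °C, dark; then citric acid, MeOH, 0 °C
Reagents that add atoms: dimethyldioxirane, CC1(C)OO1 (the TMS group of 13 and 14 comes from trimethylsilyl triflate, C[Si](C)(C)OS(=O)(=O)C(F)(F)F, and is lost on work-up)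
Why: Rubottom oxidation in which soft enolization avoids a free enolate and thus retro-oxa-Michael opening of ring C, the dioxirane should attack the electron-rich enol ether faster than the prenyl alkene and from the face anti to the 2-aryl group so that the new C3–O bond is trans to it (3R, substrate control), and mild acid opens the siloxy epoxide to the α-hydroxy ketone.

Step 8
Reactants: 15 (2R,3R)-5-(TBS-oxy)-2-[4-(TBS-oxy)phenyl]-3-hydroxy-7-methoxy-8-prenylchroman-4-one
Product: 16 (2R,3R)-3,5-dihydroxy-2-(4-hydroxyphenyl)-7-methoxy-8-prenylchroman-4-one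
Conditions: Bu4NF, AcOH (1:1), THF, 0 °C
Reagents that add atoms: none
Why: Fluoride-mediated cleavage of both aryl silyl ethers, buffered with acetic acid so that the base-sensitive trans-dihydroflavonol should neither epimerize at C2 or C3 nor ring-contract, while the prenyl group is inert.

Compound list
1 | 1-(2,6-dihydroxy-4-methoxyphenyl)ethanone | CC(=O)c1c(O)cc(OC)cc1O | starting material
2 | [4-(TBS-oxy)phenyl]methanol | CC(C)(C)[Si](C)(C)Oc1ccc(CO)cc1 | starting material
3 | 1-[2-{[4-(TBS-oxy)phenyl]methoxy}-6-hydroxy-4-methoxyphenyl]ethanone | CC(=O)c1c(O)cc(OC)cc1OCc1ccc(O[Si](C)(C)C(C)(C)C)cc1 | intermediate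
4 | 3-methylbut-2-en-1-ol | CC(C)=CCO | starting material
5 | 1-[2-{[4-(TBS-oxy)phenyl]methoxy}-4-methoxy-6-(prenyloxy)phenyl]ethanone | CC(=O)c1c(OCC=C(C)C)cc(OC)cc1OCc1ccc(O[Si](C)(C)C(C)(C)C)cc1 | intermediate
6 | ortho-dienone: 2-acetyl-3-{[4-(TBS-oxy)phenyl]methoxy}-5-methoxy-6-(2-methylbut-3-en-2-yl)cyclohexa-2,4-dien-1-one, racemic at C6 | CC(=O)C1=C(OCc2ccc(O[Si](C)(C)C(C)(C)C)cc2)C=C(OC)C(C(C)(C)C=C)C1=O | intermediate
7 | para-dienone: 2-acetyl-3-{[4-(TBS-oxy)phenyl]methoxy}-5-methoxy-4-prenylcyclohexa-2,5-dien-1-one, racemic at C4 | CC(=O)C1=C(OCc2ccc(O[Si](C)(C)C(C)(C)C)cc2)C(CC=C(C)C)C(OC)=CC1=O | intermediate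
8 | 1-[2-{[4-(TBS-oxy)phenyl]methoxy}-6-hydroxy-4-methoxy-3-prenylphenyl]ethanone | CC(=O)c1c(O)cc(OC)c(CC=C(C)C)c1OCc1ccc(O[Si](C)(C)C(C)(C)C)cc1 | intermediate
9 | 1-[6-(TBS-oxy)-2-{[4-(TBS-oxy)phenyl]methoxy}-4-methoxy-3-prenylphenyl]ethanone | CC(=O)c1c(O[Si](C)(C)C(C)(C)C)cc(OC)c(CC=C(C)C)c1OCc1ccc(O[Si](C)(C)C(C)(C)C)cc1 | intermediate
10 | trifluoroacetyl ketone: 4,4,4-trifluoro-1-[aryl of 9]butane-1,3-dione | O=C(CC(=O)C(F)(F)F)c1c(O[Si](C)(C)C(C)(C)C)cc(OC)c(CC=C(C)C)c1OCc1ccc(O[Si](C)(C)C(C)(C)C)cc1 | intermediate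
11 | 2-diazo-1-[6-(TBS-oxy)-2-{[4-(TBS-oxy)phenyl]methoxy}-4-methoxy-3-prenylphenyl]ethanone | [N-]=[N+]=CC(=O)c1c(O[Si](C)(C)C(C)(C)C)cc(OC)c(CC=C(C)C)c1OCc1ccc(O[Si](C)(C)C(C)(C)C)cc1 | intermediate
12 | (2S)-5-(TBS-oxy)-2-[4-(TBS-oxy)phenyl]-7-methoxy-8-prenylchroman-4-one | COc1cc(O[Si](C)(C)C(C)(C)C)c2c(c1CC=C(C)C)O[C@H](c1ccc(O[Si](C)(C)C(C)(C)C)cc1)CC2=O | intermediate
13 | silyl enol ether: (2S)-5-(TBS-oxy)-2-[4-(TBS-oxy)phenyl]-7-methoxy-8-prenyl-4-(TMS-oxy)-2H-chromene | COc1cc(O[Si](C)(C)C(C)(C)C)c2c(c1CC=C(C)C)O[C@H](c1ccc(O[Si](C)(C)C(C)(C)C)cc1)C=C2O[Si](C)(C)C | intermediate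
14 | siloxy epoxide: 3,4-epoxide of 13, oxirane oxygen on the face opposite to the 2-aryl group | COc1cc(O[Si](C)(C)C(C)(C)C)c2c(c1CC=C(C)C)O[C@H](c1ccc(O[Si](C)(C)C(C)(C)C)cc1)[C@H]3O[C@@]23O[Si](C)(C)C | intermediate
15 | (2R,3R)-5-(TBS-oxy)-2-[4-(TBS-oxy)phenyl]-3-hydroxy-7-methoxy-8-prenylchroman-4-one (2,3-trans) | COc1cc(O[Si](C)(C)C(C)(C)C)c2c(c1CC=C(C)C)O[C@H](c1ccc(O[Si](C)(C)C(C)(C)C)cc1)[C@@H](O)C2=O | intermediate
16 | (2R,3R)-3,5-dihydroxy-2-(4-hydroxyphenyl)-7-methoxy-8-prenylchroman-4-one (2,3-trans) | COc1cc(O)c2c(c1CC=C(C)C)O[C@H](c1ccc(O)cc1)[C@@H](O)C2=O | target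

Total step count: 8. Longest linear sequence: 8 steps, from 1 (2 and 4 are bought).

Steps most likely to fail

Step 6. The carbene may be captured by the lone pair of O1 (five-membered oxonium ylide, then [1,2]-shift of the electron-rich benzyl group to the carbene carbon) faster than it inserts into the C–H bond, and an acceptor-only ketocarbene may discriminate the two benzylic hydrogens only moderately. The fallback gives up the carbene altogether, closes ring C first and sets C2 by asymmetric conjugate addition; it sets out from 1 and comes back at 12.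
- Condensation of 1 with N,N-dimethylformamide dimethyl acetal (toluene, 90 °C) should give the enaminone (E)-1-(2,6-dihydroxy-4-methoxyphenyl)-3-(dimethylamino)prop-2-en-1-one F1.
- Aqueous HCl should close it to 5-hydroxy-7-methoxychromen-4-one F2; either hydroxyl gives the same chromone because 1 is symmetric.
- Mitsunobu etherification with 4 gives 7-methoxy-5-(prenyloxy)chromen-4-one F3.
- The Eu(fod)3-catalysed para-Claisen–Cope rearrangement, a standard move on 5-prenyloxy chromones, gives 5-hydroxy-7-methoxy-8-prenylchromen-4-one F4.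
- Silylation (TBSCl, imidazole, DMF) gives 5-(TBS-oxy)-7-methoxy-8-prenylchromen-4-one F5.
- Asymmetric conjugate addition of commercial 4-(TBS-oxy)phenylboronic acid, catalysed by Pd(OCOCF3)2 and a tert-butyl pyridine-oxazoline ligand (NH4PF6, H2O, ClCH2CH2Cl, 60 °C, ligand enantiomer chosen for 2S), should deliver 12. Steps 7 and 8 then follow unchanged.

Step 7. The dioxirane may also epoxidize the trisubstituted prenyl alkene, and the 2H-chromene enol ether 13 can lose C2 integrity by reversible electrocyclic ring opening if warmed or exposed to light. The fallback replaces electrophilic oxygen transfer by an aminoxylation and reduction sequence; it sets out from 13 (made as in the first stage of step 7) and comes back at 15.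
- O-selective nitroso aldol reaction of 13 with nitrosobenzene (Et3SiOTf cat., CH2Cl2, −78 °C), which does not touch isolated alkenes, should give (2R,3R)-3-(anilinooxy)-5-(TBS-oxy)-2-[4-(TBS-oxy)phenyl]-7-methoxy-8-prenylchroman-4-one F6, again by attack anti to the 2-aryl group.
- Reductive N–O cleavage with Mo(CO)6 (MeCN–H2O, 70 °C) should give 15.

Step 3. The ortho-dienone 6 may tautomerize to the ortho-(1,1-dimethylallyl)phenol before the Cope shift, or the Lewis acid may ionize the electron-rich benzyl ether. The fallback brings the prenyl group in by direct C-alkylation and changes the order of the ether-forming steps; it sets out from 1 and comes back at 9.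
- C-prenylation of 1 (prenyl bromide, DBU, THF, rt) should give 1-(2,6-dihydroxy-4-methoxy-3-prenylphenyl)ethanone F7.
- Silylation of the less hindered hydroxyl (TBSCl 1.0 equiv, imidazole, CH2Cl2, 0 °C) should give 1-[6-(TBS-oxy)-2-hydroxy-4-methoxy-3-prenylphenyl]ethanone F8.
- Mitsunobu etherification of the remaining hydroxyl with 2 (PPh3, DIAD, THF) gives 9.
- This path is one step shorter than steps 1 to 4 but rests on two selectivities (C- versus O-alkylation, and which hydroxyl is silylated), which is why it is held in reserve.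

Further compounds
F1 | step 6 | (E)-1-(2,6-dihydroxy-4-methoxyphenyl)-3-(dimethylamino)prop-2-en-1-one | CN(C)/C=C/C(=O)c1c(O)cc(OC)cc1O
F2 | step 6 | 5-hydroxy-7-methoxychromen-4-one | COc1cc(O)c2c(c1)OC=CC2=O
F3 | step 6 | 7-methoxy-5-(prenyloxy)chromen-4-one | COc1cc(OCC=C(C)C)c2c(c1)OC=CC2=O
F4 | step 6 | 5-hydroxy-7-methoxy-8-prenylchromen-4-one | COc1cc(O)c2c(c1CC=C(C)C)OC=CC2=O
F5 | step 6 | 5-(TBS-oxy)-7-methoxy-8-prenylchromen-4-one | COc1cc(O[Si](C)(C)C(C)(C)C)c2c(c1CC=C(C)C)OC=CC2=O
F6 | step 7 | (2R,3R)-3-(anilinooxy)-5-(TBS-oxy)-2-[4-(TBS-oxy)phenyl]-7-methoxy-8-prenylchroman-4-one | COc1cc(O[Si](C)(C)C(C)(C)C)c2c(c1CC=C(C)C)O[C@H](c1ccc(O[Si](C)(C)C(C)(C)C)cc1)[C@@H](ONc1ccccc1)C2=O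
F7 | step 3 | 1-(2,6-dihydroxy-4-methoxy-3-prenylphenyl)ethanone | CC(=O)c1c(O)cc(OC)c(CC=C(C)C)c1O
F8 | step 3 | 1-[6-(TBS-oxy)-2-hydroxy-4-methoxy-3-prenylphenyl]ethanone | CC(=O)c1c(O[Si](C)(C)C(C)(C)C)cc(OC)c(CC=C(C)C)c1O
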